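**Retrosynthetic overview**

1. Numbering (eudesmane): ring A = C1 (CH bearing the benzylic carbon C1'), C2, C3, C4 (CHMe), C5, C10 (quaternary, Me); ring B = C5, C6, C7 (CH bearing CMe2OH), C8, C9, C10. Enabling feature: the C5=C6 double bond sits on the ring-fusion carbon C5, exocyclic to ring A and inside ring B, so it can be read as the surviving half of an allene C4=C5=C6.
2. Key disconnection: C3–C4 and C5–C10 by an intramolecular Diels–Alder reaction of an acyclic diene–allene (diene C10=C1–C2=C3 with CO2Me on C1, dienophile C4=C5). It closes ring A and ring B together and sets C10 and C4.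
3. Precursor: C7 and the allene axis both come from the one bought stereocentre of (S)-but-3-yn-2-ol, through an ortho ester Claisen rearrangement via the cyclic ketene acetal of δ-valerolactone. The diene ester is built by alkyne homologation, carbocupration/iodination and Stille vinylation.
4. Endgame: conjugate reduction of the C1 enoate (sets C1), isobutyl ketone, addition of 2,4,6-trimethoxyphenyl, ionic hydrogenation (sets C1'), twofold formylation, O-demethylation.
5. Relay of configuration: carbinol → (C7 + axis) → (C10 + C4) → C1 → C1'. Ring order: A and B in one step; the arene is bought.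

Key step: step 10

Remark: in the SMILES the two allene CH carbons carry explicit hydrogens, so that the axial configuration (aS) is fixed by the chirality mark on the central allene carbon.

**Step 1**
Reactants: 1 oxan-2-one (δ-valerolactone)
Product: 3 2,2-dimethoxyoxane, via lactonium tetrafluoroborate 2 (not isolated)
Conditions: Me3OBF4, CH2Cl2, rt; then NaOMe, MeOH, −78 → 0 °C
Reagents that add atoms: trimethyloxonium tetrafluoroborate, C[O+](C)C.F[B-](F)(F)F; sodium methoxide, [Na+].[O-]C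
Why: O-Methylation of the lactone carbonyl with the Meerwein salt gives a dialkoxycarbenium ion that methoxide captures at carbon (lactone ortho ester synthesis); no stereocentre is formed.

**Step 2**
Reactants: 3 2,2-dimethoxyoxane; 4 (2S)-but-3-yn-2-ol
Product: 6 (3S)-3-[(aS)-buta-1,2-dien-1-yl]oxan-2-one, via cyclic ketene acetal 5 (not isolated)
Conditions: EtCO2H (cat.), xylene, 140 °C, MeOH distilled off
Reagents that add atoms: none
Why: Johnson–Claisen rearrangement of a propargylic alcohol to an allene: exchange and loss of methanol give the ketene acetal, whose [3,3] shift is suprafacial, so the carbinol centre becomes the aS axis, and because the enol ether double bond is held in the ring (C8 cis to the ring oxygen) and the carbinol methyl stays anti to the acetal carbon in the transition state, C7 should be formed S.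

**Step 3**
Reactants: 6 (3S)-3-[(aS)-buta-1,2-dien-1-yl]oxan-2-one
Product: 7 (4S,aS)-4-(2-hydroxypropan-2-yl)octa-5,6-dien-1-ol
Conditions: MeLi, CeCl3, THF, −78 → 0 °C; aq. NH4Cl
Reagents that add atoms: methyllithium, [Li]C
Why: Twofold addition of the weakly basic methylcerium reagent to the lactone carbonyl gives the tertiary alcohol and frees the C10 hydroxyl without enolising the α-allenyl lactone, so C7 and the axis are kept.

**Step 4**
Reactants: 7 (4S,aS)-4-(2-hydroxypropan-2-yl)octa-5,6-dien-1-ol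
Product: 8 (5S)-5-[(aS)-buta-1,2-dien-1-yl]-6,6-dimethyloxan-2-ol (lactol of the δ-hydroxy aldehyde, both anomers)
Conditions: Dess–Martin periodinane, NaHCO3, CH2Cl2, 0 °C
Reagents that add atoms: none
Why: Dess–Martin oxidation acts only on the primary alcohol, and the δ-hydroxy aldehyde is obtained as its lactol (the new anomeric centre is of no consequence).

**Step 5**
Reactants: 8 (5S)-5-[(aS)-buta-1,2-dien-1-yl]-6,6-dimethyloxan-2-ol
Product: 9 (3S)-3-[(aS)-buta-1,2-dien-1-yl]-2-methylhept-6-yn-2-ol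
Conditions: MeC(O)C(N2)P(O)(OMe)2, K2CO3, MeOH, rt
Reagents that add atoms: dimethyl (1-diazo-2-oxopropyl)phosphonate, CC(=O)C(=[N+]=[N-])P(=O)(OC)OC
Why: Ohira–Bestmann (Seyferth–Gilbert) homologation of the aldehyde in equilibrium with the lactol gives the terminal alkyne under conditions mild enough for the allene; no stereocentre is touched.

**Step 6**
Reactants: 9 (3S)-3-[(aS)-buta-1,2-dien-1-yl]-2-methylhept-6-yn-2-ol
Product: 10 triethyl({(3S)-3-[(aS)-buta-1,2-dien-1-yl]-2-methylhept-6-yn-2-yl}oxy)silane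
Conditions: Et3SiOTf, 2,6-lutidine, CH2Cl2, −78 → 0 °C
Reagents that add atoms: triethylsilyl trifluoromethanesulfonate, CC[Si](CC)(CC)OS(=O)(=O)C(F)(F)F
Why: Silylation of the hindered tertiary alcohol with a silyl triflate protects it against the organometallic steps and enlarges the C7 substituent that steers the key step.

**Step 7**
Reactants: 10 triethyl({(3S)-3-[(aS)-buta-1,2-dien-1-yl]-2-methylhept-6-yn-2-yl}oxy)silane
Product: 11 methyl (6S)-6-[(aS)-buta-1,2-dien-1-yl]-7-methyl-7-[(triethylsilyl)oxy]oct-2-ynoate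
Conditions: LiN(SiMe3)2, THF, −78 °C; ClCO2Me, −78 → 0 °C
Reagents that add atoms: methyl chloroformate, COC(=O)Cl
Why: The silylamide removes only the acetylenic proton and the lithium acetylide is C-acylated by the chloroformate to the alkynoate.

**Step 8**
Reactants: 11 methyl (6S)-6-[(aS)-buta-1,2-dien-1-yl]-7-methyl-7-[(triethylsilyl)oxy]oct-2-ynoate
Product: 12 methyl (2E,6S)-6-[(aS)-buta-1,2-dien-1-yl]-2-iodo-3,7-dimethyl-7-[(triethylsilyl)oxy]oct-2-enoate
Conditions: Me2CuLi (from MeLi, CuI), THF, −78 °C; I2, −78 °C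
Reagents that add atoms: lithium dimethylcuprate, [Li+].C[Cu-]C; iodine, [I][I]
Why: Conjugate addition of the cuprate to the alkynoate is a syn carbocupration that puts the new methyl on C10 and copper on C1 on the same side, and iodinolysis of the configurationally stable alkenylcopper at −78 °C keeps this geometry (iodine trans to the C9 chain).

**Step 9**
Reactants: 12 methyl (2E,6S)-6-[(aS)-buta-1,2-dien-1-yl]-2-iodo-3,7-dimethyl-7-[(triethylsilyl)oxy]oct-2-enoate
Product: 13 methyl (2Z,6S)-6-[(aS)-buta-1,2-dien-1-yl]-2-ethenyl-3,7-dimethyl-7-[(triethylsilyl)oxy]oct-2-enoate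
Conditions: CH2=CHSnBu3, Pd2(dba)3 (cat.), AsPh3, CuI (cat.), DMF, 40 °C
Reagents that add atoms: tributyl(vinyl)stannane, C=C[Sn](CCCC)(CCCC)CCCC
Why: Stille coupling replaces iodine by vinyl with retention of the double-bond geometry and completes the 2-methoxycarbonyl diene with the C10 methyl inside (cis to vinyl) and the tether outside.

**Step 10**
Reactants: 13 methyl (2Z,6S)-6-[(aS)-buta-1,2-dien-1-yl]-2-ethenyl-3,7-dimethyl-7-[(triethylsilyl)oxy]oct-2-enoate
Product: 14 methyl (4R,6S,8aS)-4,8a-dimethyl-6-{2-[(triethylsilyl)oxy]propan-2-yl}-3,4,6,7,8,8a-hexahydronaphthalene-1-carboxylate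
Conditions: o-dichlorobenzene (0.01 M), BHT (cat.), 180 °C, sealed tube
Reagents that add atoms: none
Why: Thermal intramolecular Diels–Alder reaction in which the diene C10=C1–C2=C3 adds suprafacially across the allene double bond C4=C5 that is remote from the tether; the closest known reaction type is the intramolecular [4+2] cycloaddition of allenic dienophiles through their distal double bond, here helped by the electron-poor 2-alkoxycarbonyl diene. Ring B (C5–C6–C7–C8–C9–C10) closes by the C5–C10 bond onto the central allene carbon, so that its C5=C6 bond is the untouched half of the allene, and ring A (C10–C1–C2–C3–C4–C5) closes in the same concerted event by the C3–C4 bond. The quaternary centre C10 is controlled by C7: the tether takes the half-chair in which the CMe2OSiEt3 group is pseudoequatorial and C8 is turned away from the ester on C1, which puts the C10 methyl (inside position of the diene) on the face of ring B that carries the C7 substituent. C4 is controlled by the allene axis: the diene can reach the C4=C5 bond only from the side of C7 (the other side would need a trans double bond in ring B), and there the aS axis points the C4 methyl away from the diene (exo), which makes it cis to the C10 methyl. The step needs site selectivity between the two allene double bonds and one of four diastereomeric transition states; the first is secured because only the distal mode joins the fully substituted C10 to an unsubstituted sp carbon (the proximal mode would bond it to C6 next to the branched C7), the second by the matched pair of C7 configuration and axis made together in step 2.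

**Step 11**
Reactants: 14 methyl (4R,6S,8aS)-4,8a-dimethyl-6-{2-[(triethylsilyl)oxy]propan-2-yl}-3,4,6,7,8,8a-hexahydronaphthalene-1-carboxylate
Product: 15 methyl (1S,4R,6S,8aR)-4,8a-dimethyl-6-{2-[(triethylsilyl)oxy]propan-2-yl}-1,2,3,4,6,7,8,8a-octahydronaphthalene-1-carboxylate
Conditions: Cu(OAc)2·H2O (cat.), 1,2-bis(diphenylphosphino)benzene (cat.), (EtO)2MeSiH, t-BuOH, PhMe, rt
Reagents that add atoms: none
Why: Copper hydride conjugate reduction touches only the enoate (hydride to C2), and protonation of the resulting enolate at C1 should occur axially from the face opposite the axial C10 and C4 methyl groups, which leaves the ester cis to the C10 methyl.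

**Step 12**
Reactants: 15 methyl (1S,4R,6S,8aR)-4,8a-dimethyl-6-{2-[(triethylsilyl)oxy]propan-2-yl}-1,2,3,4,6,7,8,8a-octahydronaphthalene-1-carboxylate
Product: 17 1-[(1S,4R,6S,8aR)-4,8a-dimethyl-6-{2-[(triethylsilyl)oxy]propan-2-yl}-1,2,3,4,6,7,8,8a-octahydronaphthalen-1-yl]-3-methylbutan-1-one, via Weinreb amide 16 (not isolated)
Conditions: MeNHOMe·HCl, i-PrMgCl, THF, −20 → 0 °C; then i-BuMgBr, 0 °C → rt; aq. NH4Cl
Reagents that add atoms: isobutylmagnesium bromide, CC(C)C[Mg]Br
Why: Ester to ketone through the Weinreb amide (Weinreb ketone synthesis), whose magnesium chelate takes up only one equivalent of the Grignard reagent; the reagents are too weakly basic to epimerise C1.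

**Step 13**
Reactants: 17 1-[(1S,4R,6S,8aR)-4,8a-dimethyl-6-{2-[(triethylsilyl)oxy]propan-2-yl}-1,2,3,4,6,7,8,8a-octahydronaphthalen-1-yl]-3-methylbutan-1-one; 18 1,3,5-trimethoxybenzene
Product: 20 2-[(1S)-1-[(1R,4R,6S,8aR)-4,8a-dimethyl-6-{2-[(triethylsilyl)oxy]propan-2-yl}-1,2,3,4,6,7,8,8a-octahydronaphthalen-1-yl]-3-methylbutyl]-1,3,5-trimethoxybenzene, via tertiary benzylic alcohol 19 (not isolated)
Conditions: 18, n-BuLi, TMEDA, THF, 0 °C; CeCl3, −78 °C; 17, −78 → 0 °C; work-up; then Et3SiH, CF3CO2H, CH2Cl2, −78 °C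
Reagents that add atoms: none
Why: 1,2-Addition of the weakly basic arylcerium reagent gives a tertiary 2,4,6-trimethoxybenzylic alcohol that ionises with dilute acid at −78 °C, and ionic hydrogenation delivers hydride to the cation in the conformer that keeps C1–H in the plane beside the ortho-methoxy group (1,3-allylic strain), on the face away from the quaternary C10, which should set C1' as S.

**Step 14**
Reactants: 20 2-[(1S)-1-[(1R,4R,6S,8aR)-4,8a-dimethyl-6-{2-[(triethylsilyl)oxy]propan-2-yl}-1,2,3,4,6,7,8,8a-octahydronaphthalen-1-yl]-3-methylbutyl]-1,3,5-trimethoxybenzene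
Product: 24 5-[(1S)-1-[(1R,4R,6S,8aR)-6-(2-hydroxypropan-2-yl)-4,8a-dimethyl-1,2,3,4,6,7,8,8a-octahydronaphthalen-1-yl]-3-methylbutyl]-2,4,6-trimethoxybenzene-1,3-dicarbaldehyde, via monoformyl amino alkoxide 21 (not isolated), via bis(amino alkoxide) 22 (not isolated), via silyl-protected dialdehyde 23 (not isolated)
Conditions: n-BuLi, TMEDA, THF, 0 °C; DMF, −78 → 0 °C; n-BuLi, 0 °C; DMF; then 1 M HCl, THF, rt
Reagents that add atoms: N,N-dimethylformamide, CN(C)C=O
Why: Directed ortho-metalation and formylation: each free arene position lies between two methoxy groups, the first formyl group stays masked as its lithium α-amino alkoxide while the second position is lithiated and formylated, and aqueous acid then releases both aldehydes and cleaves the triethylsilyl ether.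

**Step 15**
Reactants: 24 5-[(1S)-1-[(1R,4R,6S,8aR)-6-(2-hydroxypropan-2-yl)-4,8a-dimethyl-1,2,3,4,6,7,8,8a-octahydronaphthalen-1-yl]-3-methylbutyl]-2,4,6-trimethoxybenzene-1,3-dicarbaldehyde
Product: 25 5-[(1S)-1-[(1R,4R,6S,8aR)-6-(2-hydroxypropan-2-yl)-4,8a-dimethyl-1,2,3,4,6,7,8,8a-octahydronaphthalen-1-yl]-3-methylbutyl]-2,4,6-trihydroxybenzene-1,3-dicarbaldehyde (target)
Conditions: NaSEt, DMF, 110 °C; then aq. HCl
Reagents that add atoms: none
Why: Thiolate O-demethylation (SN2 at methyl) is fast because every methoxy group is ortho or para to a formyl group, and the basic medium spares the tertiary alcohol and the C5=C6 bond.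

**Compound list**

1 | oxan-2-one (δ-valerolactone) | O=C1CCCCO1 | starting material
2 | 6-methoxy-3,4-dihydro-2H-pyran-1-ium tetrafluoroborate | COC1=[O+]CCCC1.F[B-](F)(F)F | intermediate
3 | 2,2-dimethoxyoxane | COC1(OC)CCCCO1 | intermediate
4 | (2S)-but-3-yn-2-ol | C[C@H](O)C#C | starting material
5 | 6-{[(2S)-but-3-yn-2-yl]oxy}-3,4-dihydro-2H-pyran | C#C[C@H](C)OC1=CCCCO1 | intermediate
6 | (3S)-3-[(aS)-buta-1,2-dien-1-yl]oxan-2-one | CC([H])=[C@@]=C([H])[C@H]1C(=O)OCCC1 | intermediate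
7 | (4S,aS)-4-(2-hydroxypropan-2-yl)octa-5,6-dien-1-ol | CC([H])=[C@@]=C([H])[C@@H](C(C)(C)O)CCCO | intermediate
8 | (5S)-5-[(aS)-buta-1,2-dien-1-yl]-6,6-dimethyloxan-2-ol (both anomers) | CC([H])=[C@@]=C([H])[C@@H]1CCC(O)OC1(C)C | intermediate
9 | (3S)-3-[(aS)-buta-1,2-dien-1-yl]-2-methylhept-6-yn-2-ol | CC([H])=[C@@]=C([H])[C@@H](C(C)(C)O)CCC#C | intermediate
10 | triethyl({(3S)-3-[(aS)-buta-1,2-dien-1-yl]-2-methylhept-6-yn-2-yl}oxy)silane | CC([H])=[C@@]=C([H])[C@@H](C(C)(C)O[Si](CC)(CC)CC)CCC#C | intermediate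
11 | methyl (6S)-6-[(aS)-buta-1,2-dien-1-yl]-7-methyl-7-[(triethylsilyl)oxy]oct-2-ynoate | CC([H])=[C@@]=C([H])[C@@H](C(C)(C)O[Si](CC)(CC)CC)CCC#CC(=O)OC | intermediate
12 | methyl (2E,6S)-6-[(aS)-buta-1,2-dien-1-yl]-2-iodo-3,7-dimethyl-7-[(triethylsilyl)oxy]oct-2-enoate | CC([H])=[C@@]=C([H])[C@@H](C(C)(C)O[Si](CC)(CC)CC)CC/C(C)=C(/I)C(=O)OC | intermediate
13 | methyl (2Z,6S)-6-[(aS)-buta-1,2-dien-1-yl]-2-ethenyl-3,7-dimethyl-7-[(triethylsilyl)oxy]oct-2-enoate | CC([H])=[C@@]=C([H])[C@@H](C(C)(C)O[Si](CC)(CC)CC)CC/C(C)=C(/C=C)C(=O)OC | intermediate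
14 | methyl (4R,6S,8aS)-4,8a-dimethyl-6-{2-[(triethylsilyl)oxy]propan-2-yl}-3,4,6,7,8,8a-hexahydronaphthalene-1-carboxylate | COC(=O)C1=CC[C@@H](C)C2=C[C@@H](C(C)(C)O[Si](CC)(CC)CC)CC[C@@]21C | intermediate
15 | methyl (1S,4R,6S,8aR)-4,8a-dimethyl-6-{2-[(triethylsilyl)oxy]propan-2-yl}-1,2,3,4,6,7,8,8a-octahydronaphthalene-1-carboxylate | COC(=O)[C@H]1CC[C@@H](C)C2=C[C@@H](C(C)(C)O[Si](CC)(CC)CC)CC[C@@]21C | intermediate
16 | (1S,4R,6S,8aR)-N-methoxy-N,4,8a-trimethyl-6-{2-[(triethylsilyl)oxy]propan-2-yl}-1,2,3,4,6,7,8,8a-octahydronaphthalene-1-carboxamide | CON(C)C(=O)[C@H]1CC[C@@H](C)C2=C[C@@H](C(C)(C)O[Si](CC)(CC)CC)CC[C@@]21C | intermediate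
17 | 1-[(1S,4R,6S,8aR)-4,8a-dimethyl-6-{2-[(triethylsilyl)oxy]propan-2-yl}-1,2,3,4,6,7,8,8a-octahydronaphthalen-1-yl]-3-methylbutan-1-one | CC(C)CC(=O)[C@H]1CC[C@@H](C)C2=C[C@@H](C(C)(C)O[Si](CC)(CC)CC)CC[C@@]21C | intermediate
18 | 1,3,5-trimethoxybenzene | COc1cc(OC)cc(OC)c1 | starting material
19 | 1-[(1S,4R,6S,8aR)-4,8a-dimethyl-6-{2-[(triethylsilyl)oxy]propan-2-yl}-1,2,3,4,6,7,8,8a-octahydronaphthalen-1-yl]-3-methyl-1-(2,4,6-trimethoxyphenyl)butan-1-ol (both epimers at C1') | CC(C)CC(O)(c1c(OC)cc(OC)cc1OC)[C@H]1CC[C@@H](C)C2=C[C@@H](C(C)(C)O[Si](CC)(CC)CC)CC[C@@]21C | intermediate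
20 | 2-[(1S)-1-[(1R,4R,6S,8aR)-4,8a-dimethyl-6-{2-[(triethylsilyl)oxy]propan-2-yl}-1,2,3,4,6,7,8,8a-octahydronaphthalen-1-yl]-3-methylbutyl]-1,3,5-trimethoxybenzene | CC(C)C[C@H](c1c(OC)cc(OC)cc1OC)[C@H]1CC[C@@H](C)C2=C[C@@H](C(C)(C)O[Si](CC)(CC)CC)CC[C@@]21C | intermediate
21 | lithium (dimethylamino)(aryl)methanolate from monoformylation of 20 (aryl = 2,4,6-trimethoxy-3-substituted phenyl, side chain as in 20) | CC(C)C[C@H](c1c(OC)c(C([O-])N(C)C)c(OC)cc1OC)[C@H]1CC[C@@H](C)C2=C[C@@H](C(C)(C)O[Si](CC)(CC)CC)CC[C@@]21C.[Li+] | intermediate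
22 | dilithium bis[(dimethylamino)methanolate] from twofold formylation of 20 | CC(C)C[C@H](c1c(OC)c(C([O-])N(C)C)c(OC)c(C([O-])N(C)C)c1OC)[C@H]1CC[C@@H](C)C2=C[C@@H](C(C)(C)O[Si](CC)(CC)CC)CC[C@@]21C.[Li+].[Li+] | intermediate
23 | 5-[(1S)-1-[(1R,4R,6S,8aR)-4,8a-dimethyl-6-{2-[(triethylsilyl)oxy]propan-2-yl}-1,2,3,4,6,7,8,8a-octahydronaphthalen-1-yl]-3-methylbutyl]-2,4,6-trimethoxybenzene-1,3-dicarbaldehyde | CC(C)C[C@H](c1c(OC)c(C=O)c(OC)c(C=O)c1OC)[C@H]1CC[C@@H](C)C2=C[C@@H](C(C)(C)O[Si](CC)(CC)CC)CC[C@@]21C | intermediate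
24 | 5-[(1S)-1-[(1R,4R,6S,8aR)-6-(2-hydroxypropan-2-yl)-4,8a-dimethyl-1,2,3,4,6,7,8,8a-octahydronaphthalen-1-yl]-3-methylbutyl]-2,4,6-trimethoxybenzene-1,3-dicarbaldehyde | CC(C)C[C@H](c1c(OC)c(C=O)c(OC)c(C=O)c1OC)[C@H]1CC[C@@H](C)C2=C[C@@H](C(C)(C)O)CC[C@@]21C | intermediate
25 | 5-[(1S)-1-[(1R,4R,6S,8aR)-6-(2-hydroxypropan-2-yl)-4,8a-dimethyl-1,2,3,4,6,7,8,8a-octahydronaphthalen-1-yl]-3-methylbutyl]-2,4,6-trihydroxybenzene-1,3-dicarbaldehyde | CC(C)C[C@H](c1c(O)c(C=O)c(O)c(C=O)c1O)[C@H]1CC[C@@H](C)C2=C[C@@H](C(C)(C)O)CC[C@@]21C | target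

**Step count and risks**

Total step count: 15. Longest linear sequence: 15 steps (1 → 25); 4 and 18 enter in steps 2 and 13.

The three steps most likely to fail:

Step 10. At the temperature that the fully substituted, electron-poor diene terminus demands, the cycloaddition may be outrun by a [1,5]-hydrogen shift from the cis methyl group of the diene or by allene oligomerisation, or it may show poor facial selectivity. The fallback sets out from 10 and comes back at 17; it uses a less substituted, ester-free diene and metal catalysis. Negishi carboalumination of the alkyne of 10 (Me3Al, Cp2ZrCl2, CH2Cl2) and coupling of the alkenylalane with (E)-(2-bromoethenyl)trimethylsilane (ZnCl2, Pd(PPh3)4) should give the silyl diene trimethyl[(1E,3E,7S)-7-[(aS)-buta-1,2-dien-1-yl]-4,8-dimethyl-8-[(triethylsilyl)oxy]nona-1,3-dien-1-yl]silane F1. The rhodium-catalysed intramolecular [4+2] reaction of dienes with allenes ([Rh(cod)Cl]2, tris(2-biphenylyl) phosphite, THF, 60 °C) should then give the allylsilane (3S,4S,6S,8aR)-4,8a-dimethyl-6-{2-[(triethylsilyl)oxy]propan-2-yl}-3-(trimethylsilyl)-3,4,6,7,8,8a-hexahydronaphthalene F2, with silicon on C3 trans to the C10 methyl. Acylation with isovaleryl chloride and TiCl4 at −78 °C (anti SE2', so the acyl group enters C1 on the face of the C10 methyl) should give the β,γ-unsaturated ketone 1-[(1S,4R,6S,8aR)-4,8a-dimethyl-6-{2-[(triethylsilyl)oxy]propan-2-yl}-1,4,6,7,8,8a-hexahydronaphthalen-1-yl]-3-methylbutan-1-one F3. Hydrogenation of its disubstituted C2=C3 bond (H2, RhCl(PPh3)3) gives 17.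

Step 13. 1,2-Addition of the bulky arylcerium reagent to the α-branched ketone may lose out to enolisation. The fallback sets out from 15 and comes back at 19; it reverses the order in which the two C1' substituents are attached. Reduction with i-Bu2AlH (CH2Cl2, −78 °C) should give the aldehyde (1S,4R,6S,8aR)-4,8a-dimethyl-6-{2-[(triethylsilyl)oxy]propan-2-yl}-1,2,3,4,6,7,8,8a-octahydronaphthalene-1-carbaldehyde F4. Addition of (2,4,6-trimethoxyphenyl)lithium, which is easy at an aldehyde, gives the secondary alcohol [(1S,4R,6S,8aR)-4,8a-dimethyl-6-{2-[(triethylsilyl)oxy]propan-2-yl}-1,2,3,4,6,7,8,8a-octahydronaphthalen-1-yl](2,4,6-trimethoxyphenyl)methanol F5 (both carbinol epimers). Dess–Martin oxidation gives the aryl ketone [(1S,4R,6S,8aR)-4,8a-dimethyl-6-{2-[(triethylsilyl)oxy]propan-2-yl}-1,2,3,4,6,7,8,8a-octahydronaphthalen-1-yl](2,4,6-trimethoxyphenyl)methanone F6. Addition of the small primary nucleophile i-BuLi/CeCl3 then gives 19, which is reduced as in step 13.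

Step 2. Transfer of the carbinol configuration to C7 may be poor if the two orientations of the ketene acetal compete, or if ring opening of the ortho ester releases an acyclic ketene acetal of undefined geometry. The fallback sets out from 1 and comes back at 7; it replaces the sigmatropic relay by auxiliary control and a stereospecific allene synthesis:
- Saponification of 1 (NaOH), silylation (t-BuMe2SiCl, imidazole) and mild hydrolysis of the silyl ester give 5-[(tert-butyldimethylsilyl)oxy]pentanoic acid F7.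
- Its mixed pivalic anhydride acylates lithiated (4S)-4-benzyl-1,3-oxazolidin-2-one to (4S)-4-benzyl-3-{5-[(tert-butyldimethylsilyl)oxy]pentanoyl}-1,3-oxazolidin-2-one F8.
- Evans syn-aldol reaction (Bu2BOTf, i-Pr2NEt, then but-2-ynal) gives (4S)-4-benzyl-3-[(2S,3S)-2-{3-[(tert-butyldimethylsilyl)oxy]propyl}-3-hydroxyhex-4-ynoyl]-1,3-oxazolidin-2-one F9.
- MeOMgBr displaces the auxiliary to methyl (2S,3S)-2-{3-[(tert-butyldimethylsilyl)oxy]propyl}-3-hydroxyhex-4-ynoate F10.
- MeMgBr/CeCl3 gives (3S,4S)-3-{3-[(tert-butyldimethylsilyl)oxy]propyl}-2-methylhept-5-yne-2,4-diol F11.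
- Mitsunobu reaction of the secondary propargylic alcohol with 2-nitrobenzenesulfonylhydrazine (PPh3, DEAD, −15 °C → rt), followed by loss of sulfinic acid and suprafacial loss of N2 from the propargylic diazene, gives (3S)-3-[(aS)-buta-1,2-dien-1-yl]-6-[(tert-butyldimethylsilyl)oxy]-2-methylhexan-2-ol F12 stereospecifically.
- Bu4NF removes the silyl ether to give 7.

**Further compounds**

F1 | step 10 | trimethyl[(1E,3E,7S)-7-[(aS)-buta-1,2-dien-1-yl]-4,8-dimethyl-8-[(triethylsilyl)oxy]nona-1,3-dien-1-yl]silane | CC([H])=[C@@]=C([H])[C@@H](C(C)(C)O[Si](CC)(CC)CC)CC/C(C)=C/C=C/[Si](C)(C)C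
F2 | step 10 | (3S,4S,6S,8aR)-4,8a-dimethyl-6-{2-[(triethylsilyl)oxy]propan-2-yl}-3-(trimethylsilyl)-3,4,6,7,8,8a-hexahydronaphthalene | C1=C[C@H]([Si](C)(C)C)[C@@H](C)C2=C[C@@H](C(C)(C)O[Si](CC)(CC)CC)CC[C@@]21C
F3 | step 10 | 1-[(1S,4R,6S,8aR)-4,8a-dimethyl-6-{2-[(triethylsilyl)oxy]propan-2-yl}-1,4,6,7,8,8a-hexahydronaphthalen-1-yl]-3-methylbutan-1-one | CC(C)CC(=O)[C@H]1C=C[C@@H](C)C2=C[C@@H](C(C)(C)O[Si](CC)(CC)CC)CC[C@@]21C
F4 | step 13 | (1S,4R,6S,8aR)-4,8a-dimethyl-6-{2-[(triethylsilyl)oxy]propan-2-yl}-1,2,3,4,6,7,8,8a-octahydronaphthalene-1-carbaldehyde | O=C[C@H]1CC[C@@H](C)C2=C[C@@H](C(C)(C)O[Si](CC)(CC)CC)CC[C@@]21C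
F5 | step 13 | [(1S,4R,6S,8aR)-4,8a-dimethyl-6-{2-[(triethylsilyl)oxy]propan-2-yl}-1,2,3,4,6,7,8,8a-octahydronaphthalen-1-yl](2,4,6-trimethoxyphenyl)methanol (both carbinol epimers) | OC(c1c(OC)cc(OC)cc1OC)[C@H]1CC[C@@H](C)C2=C[C@@H](C(C)(C)O[Si](CC)(CC)CC)CC[C@@]21C
F6 | step 13 | [(1S,4R,6S,8aR)-4,8a-dimethyl-6-{2-[(triethylsilyl)oxy]propan-2-yl}-1,2,3,4,6,7,8,8a-octahydronaphthalen-1-yl](2,4,6-trimethoxyphenyl)methanone | O=C(c1c(OC)cc(OC)cc1OC)[C@H]1CC[C@@H](C)C2=C[C@@H](C(C)(C)O[Si](CC)(CC)CC)CC[C@@]21C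
F7 | step 2 | 5-[(tert-butyldimethylsilyl)oxy]pentanoic acid | CC(C)(C)[Si](C)(C)OCCCCC(=O)O
F8 | step 2 | (4S)-4-benzyl-3-{5-[(tert-butyldimethylsilyl)oxy]pentanoyl}-1,3-oxazolidin-2-one | CC(C)(C)[Si](C)(C)OCCCCC(=O)N1[C@@H](Cc2ccccc2)COC1=O
F9 | step 2 | (4S)-4-benzyl-3-[(2S,3S)-2-{3-[(tert-butyldimethylsilyl)oxy]propyl}-3-hydroxyhex-4-ynoyl]-1,3-oxazolidin-2-one | CC#C[C@@H](O)[C@H](CCCO[Si](C)(C)C(C)(C)C)C(=O)N1[C@@H](Cc2ccccc2)COC1=O
F10 | step 2 | methyl (2S,3S)-2-{3-[(tert-butyldimethylsilyl)oxy]propyl}-3-hydroxyhex-4-ynoate | CC#C[C@@H](O)[C@H](CCCO[Si](C)(C)C(C)(C)C)C(=O)OC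
F11 | step 2 | (3S,4S)-3-{3-[(tert-butyldimethylsilyl)oxy]propyl}-2-methylhept-5-yne-2,4-diol | CC#C[C@@H](O)[C@H](CCCO[Si](C)(C)C(C)(C)C)C(C)(C)O
F12 | step 2 | (3S)-3-[(aS)-buta-1,2-dien-1-yl]-6-[(tert-butyldimethylsilyl)oxy]-2-methylhexan-2-ol | CC([H])=[C@@]=C([H])[C@@H](C(C)(C)O)CCCO[Si](C)(C)C(C)(C)C
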